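**Assumption:** the target is the 2,3-trans (2R,3R) dihydroflavonol with both prenyls on carbon, as its SMILES specifies. Stereochemistry is assigned from CIP analysis of the SMILES.

## Retrosynthetic overview
1. Target ⇐ removal of three aryl MOM groups from the protected dihydroflavonol **14**.
2. **14** ⇐ radical ring closure: acyl radical from hydroxy-acid **13** attacks the free A-ring C–H, forming the C4–C4a bond and the pyranone ring last.
3. **13** ⇐ SN2 opening of trans-glycidic acid **12** by the hindered phenol **5** at the benzylic carbon. This inverts C2 and retains C3, giving (2R,3R).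
4. **12** ⇐ organocatalytic epoxidation of cinnamaldehyde **10**, which ignores the prenyl alkenes. **10** ⇐ Heck coupling of aryl iodide **8** with acrolein.
5. Phenol **5** ⇐ resorcinol by C–H borylation/oxidation and C-prenylation. Ring order: epoxide (Step 7), then pyranone (Step 10).

## Route

**Step 1**
Reactants: **1** resorcinol
Product: **2** 1,3-bis(methoxymethoxy)benzene
Conditions: NaH, MOMCl, THF, 0 °C → rt
Reagents that add atoms: MOMCl, ClCOC
Why: Williamson-type O-protection gives a 1,3-dialkoxyarene suited to sterically controlled borylation.

**Step 2**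
Reactants: **2**
Product: **3** 3,5-bis(methoxymethoxy)phenol
Conditions: [Ir(cod)OMe]2, dtbpy, B2pin2, THF, 80 °C; then NaBO3·4H2O, THF/H2O, rt (one pot)
Reagents that add atoms: sodium perborate, [Na+].[B-]1(O)(O)OO1 (supplies the phenolic O; B2pin2 is lost as borate)
Why: Ir-catalysed C–H borylation of a 1,3-disubstituted arene occurs at C5 for steric reasons, and oxidative deborylation gives the 1,3,5-trioxygenated ring, which is not available from any starting material of eight or fewer heavy atoms.

**Step 3**
Reactants: **3**, **4** prenyl bromide
Product: **5** 2-prenyl-3,5-bis(MOMO)phenol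
Conditions: NaOH (1.1 equiv), H2O/THF 1:1, 0 °C → rt
Reagents that add atoms: none
Why: "On-water" phenoxide C-alkylation (SN2 at the primary carbon) gives normal prenyl. The two ortho positions are equivalent, and the para position between two OMOM groups is hindered.

**Step 4**
Reactants: **6** 4-iodophenol, **4**
Product: **7** 4-iodo-2-prenylphenol
Conditions: NaOH, H2O/THF, 0 °C → rt
Reagents that add atoms: none
Why: The same ortho C-alkylation is cleaner here because the para position is blocked by iodine.

**Step 5**
Reactants: **7**
Product: **8** 4-iodo-1-(methoxymethoxy)-2-prenylbenzene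
Conditions: NaH, MOMCl, THF, 0 °C → rt
Reagents that add atoms: MOMCl, ClCOC
Why: Masks the B-ring phenol so it cannot compete as a nucleophile or form a quinone methide later.

**Step 6**
Reactants: **8**, **9** acrolein
Product: **10** (E)-3-[4-(MOMO)-3-prenylphenyl]propenal
Conditions: Pd(OAc)2 (5 mol%), Bu4NCl, NaHCO3, DMF, 80 °C
Reagents that add atoms: none
Why: Jeffery-type Heck reaction of an aryl iodide with an enal gives the E-cinnamaldehyde. The hindered trisubstituted prenyl alkene is inert under these conditions.

**Step 7**
Reactants: **10**
Product: **11** (2R,3S)-3-[4-(MOMO)-3-prenylphenyl]oxirane-2-carbaldehyde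
Conditions: 30% aq. H2O2, (R)-bis[3,5-(CF3)2C6H3]prolinol TMS ether (10 mol%), CH2Cl2, rt
Reagents that add atoms: H2O2, OO
Why: Iminium-catalysed nucleophilic (Jørgensen–Hayashi) epoxidation is chemoselective for the enal over the prenyl alkene. It sets both epoxide stereocentres in the trans (2R,3S) arrangement; the (R)-catalyst enantiomer is chosen by the iminium facial model.

**Step 8**
Reactants: **11**
Product: **12** (2R,3S)-3-[4-(MOMO)-3-prenylphenyl]oxirane-2-carboxylic acid
Conditions: NaClO2, NaH2PO4, 2-methyl-2-butene, t-BuOH/H2O, 0 °C
Reagents that add atoms: NaClO2, [Na+].[O-]Cl=O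
Why: Pinnick oxidation leaves the stereocentres untouched, and the alkene scavenger protects the prenyl group from HOCl.

**Step 9**
Reactants: **12**, **5**
Product: **13** (2R,3R)-2-hydroxy-3-aryl-3-aryloxypropanoic acid: 3-[2-prenyl-3,5-bis(MOMO)phenoxy]-3-[4-(MOMO)-3-prenylphenyl]-2-hydroxypropanoic acid
Conditions: Cs2CO3 (2.5 equiv), DMF, 50 °C; then aq. NaH2PO4
Reagents that add atoms: none
Why: Phenoxide opens the glycidate at the benzylic carbon (β to the carboxylate), as in diltiazem-type glycidate openings. This is SN2 with inversion at C2, giving R from S, and retention at C3, which stays R; this sets the trans (2R,3R) relationship.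

**Step 10**
Reactants: **13**
Product: **14** (2R,3R)-3-hydroxy-5,7,4'-tris(MOMO)-8,3'-diprenylflavanone
Conditions: 4CzIPN (2 mol%), PPh3 (2 equiv), Co(dmgH)2PyCl (5 mol%), MeCN, blue LEDs, rt
Reagents that add atoms: none (PPh3 removes the acid oxygen as Ph3P=O; H2 is evolved)
Why: Proposed new method: PPh3•+ (from reductive quenching of excited 4CzIPN) is trapped by the carboxylate. β-Scission of the phosphoranyl radical gives the acyl radical, which undergoes intramolecular homolytic aromatic substitution at the only free A-ring carbon. Cobaloxime-mediated oxidative rearomatisation with H2 release closes the chromanone. The closest known chemistry is PPh3-mediated photocatalytic acyl-radical generation from acids combined with intramolecular radical acylation of arenes. The ring-forming step touches neither C2 nor C3, so both stereocentres are carried through unchanged, and the 2,3-trans product is also the thermodynamically preferred one.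

**Step 11**
Reactants: **14**
Product: **15** Lespedezaflavanone C
Conditions: TMSOTf, 2,2'-bipyridyl, CH2Cl2, 0 °C → rt; then H2O
Reagents that add atoms: none (MOM groups are removed)
Why: The TMSOTf/bipyridyl system cleaves aryl MOM ethers under non-protic, non-basic conditions, which avoids prenyl-chroman cyclisation and C2/C3 epimerisation or ring opening.

## Compound list
1 | resorcinol (8 heavy atoms) | Oc1cccc(O)c1 | starting material
2 | 1,3-bis(methoxymethoxy)benzene | COCOc1cccc(OCOC)c1 | intermediate
3 | 3,5-bis(methoxymethoxy)phenol | COCOc1cc(O)cc(OCOC)c1 | intermediate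
4 | prenyl bromide (6 heavy atoms) | CC(C)=CCBr | starting material
5 | 2-prenyl-3,5-bis(methoxymethoxy)phenol | CC(C)=CCc1c(O)cc(OCOC)cc1OCOC | intermediate
6 | 4-iodophenol (8 heavy atoms) | Oc1ccc(I)cc1 | starting material
7 | 4-iodo-2-prenylphenol | CC(C)=CCc1cc(I)ccc1O | intermediate
8 | 4-iodo-1-(methoxymethoxy)-2-prenylbenzene | CC(C)=CCc1cc(I)ccc1OCOC | intermediate
9 | acrolein (4 heavy atoms) | C=CC=O | starting material
10 | (E)-3-[4-(MOMO)-3-prenylphenyl]propenal | CC(C)=CCc1cc(/C=C/C=O)ccc1OCOC | intermediate
11 | (2R,3S)-epoxy aldehyde | O=C[C@@H]1O[C@H]1c1ccc(OCOC)c(CC=C(C)C)c1 | intermediate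
12 | (2R,3S)-epoxy acid | OC(=O)[C@@H]1O[C@H]1c1ccc(OCOC)c(CC=C(C)C)c1 | intermediate
13 | (2R,3R)-hydroxy acid | OC(=O)[C@H](O)[C@H](Oc1c(CC=C(C)C)c(OCOC)cc(OCOC)c1)c1ccc(OCOC)c(CC=C(C)C)c1 | intermediate
14 | (2R,3R)-tris-MOM dihydroflavonol | CC(C)=CCc1cc([C@H]2Oc3c(CC=C(C)C)c(OCOC)cc(OCOC)c3C(=O)[C@@H]2O)ccc1OCOC | intermediate
15 | Lespedezaflavanone C | CC(C)=CCc1cc([C@H]2Oc3c(CC=C(C)C)c(O)cc(O)c3C(=O)[C@@H]2O)ccc1O | target

## Totals
Total steps: 11. Longest linear sequence: 8 (4-iodophenol → 7 → 8 → 10 → 11 → 12 → 13 → 14 → 15).

## Three steps most likely to fail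
1. **Step 10 (radical acylation).** The α-oxygenated acyl radical can decarbonylate, and competing indanone formation on the B ring is possible. Fallback: brominate or iodinate the A-ring C–H of 13 (NIS), convert the acid to its S-2-pyridyl thioester, and close the ring by Ni/Mn reductive intramolecular acyl–aryl coupling, so that an acyl-Ni species replaces the free acyl radical.
2. **Steps 3 and 4 (direct C-prenylation).** O- versus C-alkylation, bis-alkylation and para attack can all lower the yield. Fallback: O-allylation, aromatic Claisen rearrangement to the ortho-allyl phenol, then Ru-catalysed cross-metathesis with 2-methyl-2-butene to give the prenyl group. This adds steps but avoids direct alkylation.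
3. **Step 9 (glycidate opening).** The p-alkoxybenzylic centre may leak through SN1, and C2-attack is a possible regio-problem, which erodes stereo-integrity. Fallback: reduce 11 to the epoxy alcohol, open it at C3 with phenol 5 using Ti(OiPr)4 (Caron–Sharpless), then oxidise the primary alcohol to acid 13 with TEMPO/BAIB followed by NaClO2. This uses Lewis-acid chelation control instead of a free-phenoxide SN2.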